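Atom numbering used throughout: C1 is the ring carbon bearing the methylidene, then C2, C3 (CHOH), C4 (CHBr), C5 (CMe2), C6 (spiro carbon), C7, C8, C9 (C(OH)CH3), C10 (CHCl), C11. Ring A is C1–C6 and ring B is C6–C11.

## The problem

The target 25 is a spiro[5.5]undecane whose rings A and B share the quaternary carbon C6. In ring A, C6 lies between a second quaternary carbon (C5, gem-dimethyl) and the sp2 carbon C1 with its exocyclic methylidene, so two adjacent fully substituted carbons must be joined and a ring closed onto them. The five stereocentres form two pairs, C3/C4 (hydroxyl cis to bromine) and C9/C10 (hydroxyl cis to chlorine, methyl trans), linked only through C6, which is stereogenic solely because C10 and not C8 carries chlorine. Within each pair control is available: C4 can direct C3 in the reduction of an α-bromo ketone, and C10 can direct C9 in an addition to an α-chloro ketone. C6 can direct the face at C10 once ring B is a chair with the C5 arm equatorial and the C1 arm axial. The ring A pair is too remote to decide between C8 and C10, so two reagent-controlled events are needed. The methylidene is the most fragile group: acid moves it into the ring, and whenever C3 is a ketone it is β,γ-unsaturated and slips into conjugation under acid or base. The secondary bromide, the tertiary chlorohydrin and any α-halo ketone on the way are also intolerant of strong base. The key step rests on one feature: C1 sits between C6 and C2, and C2 is α to the oxygenated C3. With C3 as a ketone, C2 is an enol carbon, and the C1 methylidene is what an ethynyl group on C6 becomes when that enol adds across it.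

## Retrosynthesis

25 to 24: the C9–CH3 bond is cut. A methyl nucleophile adding to an α-chloro ketone gives the hydroxyl cis to chlorine, whereas any alkene-based chlorohydrin synthesis would give the trans isomer. The precursor 24 has one stereocentre fewer. The forward step must attack the locked ring B chair along the equatorial direction.

24 to 23: the C10–Cl bond is cut. Ring B of 23 is symmetric, so this one bond creates C10 and C6 together. Carrying a stereogenic C6 from an earlier stage would require an enantioselective quaternary-carbon construction whose two arms differ only at a distant position. The forward step must choose C10 over C8 (catalyst) and the face anti to the axial C1 arm (substrate).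

23 to 22: the ring B ketone is masked as its dioxolane. The ketal keeps ring B inert and symmetric through all ring A chemistry.

22 to 21: the C3–H bond is cut. Reduction of an α-bromo ketone gives the cis bromohydrin directly, while bromohydroxylation of a C3–C4 alkene would give the trans one. Ketone 21 is racemic at C4 but epimerises easily, so a dynamic kinetic reduction can set C3 and C4 together.

21 to 18 to 16: the carboxyl carbon is put back on C2 and the C4–Br bond is cut. In 21 the more acidic α-position is the allylic C2, so direct bromination would go to the wrong side. In 16 the ester makes C2 the first site deprotonated and leaves C4 for the second, so the dianion places bromine at C4.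

16 to 15: the C1–C2 bond is cut (key step). This opens ring A to an acyclic β-keto ester carrying an ethynyl group on C6. The alternative cuts within ring A (C2–C3, C3–C4, or a bond to a quaternary carbon) would each either create a stereocentre in the ring-forming step or require closing onto a quaternary carbon. The forward reaction is a 6-exo-dig Conia-ene closure that gives the methylidene and the C3 carbonyl at the correct oxidation levels without creating a stereocentre.

15 to 13 and 14: the C2–C3 bond is cut. Homologation of aldehyde 13 with diazo ester 14 gives the β-keto ester in one step. An acetate Claisen route would need the carboxylic acid and an activation step.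

13 back to 8: these are functional group changes only, except that the terminal alkyne carbon is added to the aldehyde on C6 (10 to 11). The hindered carbinol on C6 is converted first while the other primary alcohol is silylated (9), then that alcohol is released (12) and oxidised (13).

8 to 6: both primary alcohols come from the acid and the vinyl group of 6, by reduction and anti-Markovnikov hydration in one operation.

6 to 3: the C5–C6 bond is cut. An Ireland–Claisen rearrangement forms the two adjacent quaternary carbons intramolecularly; alkylation with a tertiary electrophile or conjugate addition to a β,β-disubstituted acceptor would not. It leaves a carboxyl on C6 and a vinyl group on C5 as the two handles.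

3 to 1 and 2: the ester C–O bond is cut, giving a commercial ketal acid and prenyl bromide.

## Roads not taken

Alternative 1: The cut removes C10 with its chlorine (bonds C9–C10 and C10–C11), contracting ring B to the spiro silyloxycyclopentadiene A2. In the forward sense dichlorocarbene would add to the silyl enol ether double bond of A2. The dichlorocyclopropane would then open with loss of chloride and silyl to the spiro 2-chlorocyclohexa-2,5-dienone A1.
- Merits: the position of chlorine is fixed by the position of the enol ether, so no late choice between C8 and C10 is needed, and ring A arrives complete. In this respect it is better than the chosen plan.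
- Weak points: A2 offers the carbene two further electron-rich alkenes (the second diene bond and the C1 methylidene), and silyloxycyclopentadienes dimerise readily. A1 must then lose two enone double bonds in the presence of a secondary bromide, an enone-bound chlorine and the methylidene, and the reduction of the C10–C11 bond would have to set C10. The configuration at C6 must already be present in A2, which shifts the problem to an enantioselective spiro[4.5] synthesis.
- Against this, the chosen plan keeps ring B saturated and symmetric until one catalytic step sets C6 and C10, and needs no reduction next to a halide.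

Alternative 2: The cut is C6–C7. The phenolate of the iodo phenol A4 would be alkylated through its para carbon by the tethered primary iodide, closing ring B and giving the spiro 3-methoxy-5-methylcyclohexa-2,5-dienone A3.
- Merits: this is the shortest access to the spirocycle, from a cheap orcinol ether, and dearomatising para-alkylation is reliable; in step count to a spiro intermediate it beats the chosen plan.
- Weak points: A3 has neither the C5 gem-dimethyl group nor the C1 methylidene. The second methyl would have to be added by conjugate addition to a β-substituted dienone carbon next to the spiro centre, an intermolecular construction of adjacent quaternary carbons. The vinylogous ester would then have to be converted into a methylidene at the more hindered carbonyl of a β-diketone. A3 is achiral, so every stereocentre remains to be set, as in the chosen plan.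
- Against this, the chosen plan builds C5–C6 at the start by a sigmatropic shift, and its key step delivers C1=CH2 and C3=O directly.

Alternative 3: The cut is C2–C3. Me2AlCl would activate the α-bromo aldehyde A6; its carbonyl carbon would bond to the isopropenyl CH2 with hydrogen transfer from the methyl group. This closes ring A and gives the cis bromohydrin A5, which is the same compound as 22.
- Merits: ring A, the methylidene and the C3 carbinol arise in one step, C3 is never a ketone, and there is no ester to remove. In step count after ring closure and in avoiding the β,γ-unsaturated ketone this road is better than the chosen one.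
- Weak points: everything rests on A6. Its C4 centre must be made enantiopure and must survive a Lewis acid that promotes enolisation of α-bromo aldehydes, and nothing downstream can correct an erosion. The cis relationship must come from the cyclic transition state alone. Me2AlCl can also transfer methyl or chloride, or open a cationic pathway at the 1,1-disubstituted alkene. The isopropenyl group on C6 next to quaternary C5 is itself hard to install.
- Against this, the chosen plan sets C3 and C4 with an enzyme on a substrate whose lability is an asset, and closes ring A in a catalytic step that forms no stereocentre and has close precedent.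

Key step: step 10

The amine of step 15 is defined as the antipode that chlorinates the enamine toward C10 on the face anti to the C1 arm.

## Steps

Step 1
Reactants: 1 1,4-dioxaspiro[4.5]decane-8-carboxylic acid; 2 1-bromo-3-methylbut-2-ene
Product: 3 3-methylbut-2-en-1-yl 1,4-dioxaspiro[4.5]decane-8-carboxylate
Conditions: K2CO3, DMF, rt
Reagents that add atoms: none
Why: Carboxylate O-alkylation (SN2) of the potassium salt of 1 by the primary allylic bromide at its unsubstituted terminus; the ketal is inert to carbonate.

Step 2
Reactants: 3 3-methylbut-2-en-1-yl 1,4-dioxaspiro[4.5]decane-8-carboxylate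
Product: 6 8-(2-methylbut-3-en-2-yl)-1,4-dioxaspiro[4.5]decane-8-carboxylic acid, via silyl ketene acetal 4 (not isolated), via trimethylsilyl ester 5 (not isolated)
Conditions: LDA, THF, −78 °C; TMSCl, −78 °C to rt, then 65 °C; H2O
Reagents that add atoms: none
Why: Ireland–Claisen rearrangement: O-silylation of the ester enolate gives 4, whose [3,3] shift through a chair transition state joins the enolate carbon C6 to the dimethyl-substituted allyl terminus C5, so both quaternary carbons are made intramolecularly; heating is needed because both termini are fully substituted. No stereocentre arises, since ring B is symmetric and C5 carries two methyl groups.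

Step 3
Reactants: 6 8-(2-methylbut-3-en-2-yl)-1,4-dioxaspiro[4.5]decane-8-carboxylic acid
Product: 8 3-[8-(hydroxymethyl)-1,4-dioxaspiro[4.5]decan-8-yl]-3-methylbutan-1-ol, via organoborane 7 (not isolated)
Conditions: BH3·SMe2, THF, 0 °C to rt; then NaOH, H2O2, 0 °C
Reagents that add atoms: hydrogen peroxide, OO
Why: Borane reduces the carboxylic acid through its acyloxyborane and hydroborates the vinyl group with boron on the terminal carbon, the internal one being attached to quaternary C5; oxidation of the C–B bond with retention gives the primary alcohol (hydroboration–oxidation). The dioxolane is stable to borane at room temperature.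

Step 4
Reactants: 8 3-[8-(hydroxymethyl)-1,4-dioxaspiro[4.5]decan-8-yl]-3-methylbutan-1-ol
Product: 9 [8-(4-{[tert-butyl(dimethyl)silyl]oxy}-2-methylbutan-2-yl)-1,4-dioxaspiro[4.5]decan-8-yl]methanol
Conditions: TBSCl (1.05 equiv), imidazole, CH2Cl2, −20 °C
Reagents that add atoms: tert-butyldimethylsilyl chloride, CC(C)(C)[Si](C)(C)Cl
Why: Selective silylation of the less hindered primary alcohol: the hydroxymethyl group on C6 is neopentyl and lies between two quaternary carbons, whereas the other hydroxyl is two methylenes away from C5.

Step 5
Reactants: 9 [8-(4-{[tert-butyl(dimethyl)silyl]oxy}-2-methylbutan-2-yl)-1,4-dioxaspiro[4.5]decan-8-yl]methanol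
Product: 10 8-(4-{[tert-butyl(dimethyl)silyl]oxy}-2-methylbutan-2-yl)-1,4-dioxaspiro[4.5]decane-8-carbaldehyde
Conditions: Dess–Martin periodinane, pyridine, CH2Cl2, rt
Reagents that add atoms: none
Why: Dess–Martin oxidation of the hindered primary alcohol under buffered, non-aqueous conditions; the aldehyde has no α-hydrogen and cannot enolise.

Step 6
Reactants: 10 8-(4-{[tert-butyl(dimethyl)silyl]oxy}-2-methylbutan-2-yl)-1,4-dioxaspiro[4.5]decane-8-carbaldehyde
Product: 11 tert-butyl{[3-(8-ethynyl-1,4-dioxaspiro[4.5]decan-8-yl)-3-methylbutyl]oxy}dimethylsilane
Conditions: dimethyl (1-diazo-2-oxopropyl)phosphonate, K2CO3, MeOH, 0 °C to rt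
Reagents that add atoms: dimethyl (1-diazo-2-oxopropyl)phosphonate, COP(=O)(OC)C(=[N+]=[N-])C(C)=O
Why: Ohira–Bestmann (Seyferth–Gilbert) homologation: the diazomethylphosphonate anion released by methanolysis adds to the non-enolisable aldehyde, and loss of phosphate and N2 with a 1,2-hydrogen shift of the alkylidene carbene gives the terminal alkyne. The silyl ether and the ketal are stable to K2CO3 in methanol.

Step 7
Reactants: 11 tert-butyl{[3-(8-ethynyl-1,4-dioxaspiro[4.5]decan-8-yl)-3-methylbutyl]oxy}dimethylsilane
Product: 12 3-(8-ethynyl-1,4-dioxaspiro[4.5]decan-8-yl)-3-methylbutan-1-ol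
Conditions: TBAF, THF, 0 °C to rt
Reagents that add atoms: none
Why: Fluoride-induced cleavage of the silyl ether; nothing else in 11 is fluoride-labile.

Step 8
Reactants: 12 3-(8-ethynyl-1,4-dioxaspiro[4.5]decan-8-yl)-3-methylbutan-1-ol
Product: 13 3-(8-ethynyl-1,4-dioxaspiro[4.5]decan-8-yl)-3-methylbutanal
Conditions: Dess–Martin periodinane, pyridine, CH2Cl2, 0 °C to rt
Reagents that add atoms: none
Why: Dess–Martin oxidation of the primary alcohol to the aldehyde; the product is carried on without storage because its α-methylene is enolisable.

Step 9
Reactants: 13 3-(8-ethynyl-1,4-dioxaspiro[4.5]decan-8-yl)-3-methylbutanal; 14 tert-butyl diazoacetate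
Product: 15 tert-butyl 5-(8-ethynyl-1,4-dioxaspiro[4.5]decan-8-yl)-5-methyl-3-oxohexanoate
Conditions: SnCl2 (10 mol %), CH2Cl2, rt
Reagents that add atoms: none
Why: Roskamp reaction: the SnCl2-activated aldehyde is attacked by the diazo carbon of 14, and a 1,2-hydride shift with loss of N2 gives the β-keto ester directly, adding C2 and the carboxyl carbon. The mild Lewis acid leaves the terminal alkyne and the ketal untouched.

Step 10
Reactants: 15 tert-butyl 5-(8-ethynyl-1,4-dioxaspiro[4.5]decan-8-yl)-5-methyl-3-oxohexanoate
Product: 16 tert-butyl 11-hydroxy-13,13-dimethyl-9-methylidene-1,4-dioxadispiro[4.2.5.2]pentadec-10-ene-10-carboxylate (cyclic β-keto ester of ring A, enol form)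
Conditions: In(NTf2)3 (5 mol %), toluene, 60 °C
Reagents that add atoms: none
Why: Conia-ene cycloisomerisation under trivalent indium catalysis: In(NTf2)3 exchanges one triflimide for the enol proton of 15, giving an indium enolate chelated through the ketone and ester oxygens, and HNTf2. The tethered alkyne binds the same metal and the enolate carbon C2 adds to its internal carbon C1 in a syn carbometalation; protonation of the vinyl–indium bond by HNTf2 releases the methylidene and returns the catalyst. The closest known reaction is the indium-catalysed cyclisation of ω-alkynyl β-keto esters tethered through the ketone side, which closes six-membered and larger rings. Ring A is closed in the 6-exo-dig mode and C1–C2 is the only skeletal bond formed. No stereocentre is created, because ring B is symmetric and C2 is an enol carbon in 16. The step needs C- rather than O-attack, exo rather than 7-endo closure, and an alkene that stays exocyclic. The chelate holds C2, not oxygen, over the alkyne; the terminal alkyne and the ring size fix the exo mode; and the two fully substituted carbons C5 and C6 in the tether compress it toward closure. The product rests as its hydrogen-bonded enol as long as the medium is kept free of strong protic acid.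

Step 11
Reactants: 16 tert-butyl 11-hydroxy-13,13-dimethyl-9-methylidene-1,4-dioxadispiro[4.2.5.2]pentadec-10-ene-10-carboxylate
Product: 18 tert-butyl 12-bromo-11-hydroxy-13,13-dimethyl-9-methylidene-1,4-dioxadispiro[4.2.5.2]pentadec-10-ene-10-carboxylate (racemic), via dilithium dianion 17 (not isolated)
Conditions: LDA (2.3 equiv), THF, −78 to 0 °C; then added to BrCl2C–CCl2Br, THF, −78 °C; AcOH
Reagents that add atoms: 1,2-dibromo-1,1,2,2-tetrachloroethane, BrC(Cl)(Cl)C(Cl)(Cl)Br
Why: Bromination of a β-keto ester dianion: the first equivalent of base gives the chelated C2 enolate and the second removes a proton from C4, the only acidic position left. The last-formed, most basic carbanion centre takes bromine from the halogen donor, as in γ-alkylation of such dianions, so the ester steers bromine to C4 and away from the allylic C2. C4 is formed as a racemate, which step 13 resolves dynamically.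

Step 12
Reactants: 18 tert-butyl 12-bromo-11-hydroxy-13,13-dimethyl-9-methylidene-1,4-dioxadispiro[4.2.5.2]pentadec-10-ene-10-carboxylate
Product: 21 10-bromo-9,9-dimethyl-13-methylidene-1,4-dioxadispiro[4.2.5.2]pentadecan-11-one (racemic), via bis(trimethylsilyl) derivative 19 (not isolated), via β-keto acid 20 (not isolated)
Conditions: TMSOTf, 2,6-lutidine, CH2Cl2, 0 °C; then phosphate buffer pH 7, THF, 30 °C
Reagents that add atoms: none
Why: The silyl triflate converts the tert-butyl ester into a silyl ester with loss of isobutene (the enol is silylated at the same time), and buffered hydrolysis gives the β-keto acid, which loses CO2 through its dienol. Kinetic protonation of the dienol at C2 gives the β,γ-unsaturated ketone; no strong protic acid is present, so the methylidene and the dioxolane should persist.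

Step 13
Reactants: 21 10-bromo-9,9-dimethyl-13-methylidene-1,4-dioxadispiro[4.2.5.2]pentadecan-11-one
Product: 22 (10S,11R)-10-bromo-9,9-dimethyl-13-methylidene-1,4-dioxadispiro[4.2.5.2]pentadecan-11-ol
Conditions: ketoreductase (panel-selected), NADP+ (cat.), iPrOH, phosphate buffer pH 7.5, DMSO, 30 °C
Reagents that add atoms: none
Why: Ketoreductase reduction with dynamic kinetic resolution: the α-bromo ketone epimerises at C4 through its enol in the buffer while the enzyme reduces only the (4S)-ketone and delivers hydride to the face that gives the (3R)-alcohol. C3 and C4 are thus both set by the enzyme and the racemate converges on the cis bromohydrin; isopropanol regenerates the cofactor.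

Step 14
Reactants: 22 (10S,11R)-10-bromo-9,9-dimethyl-13-methylidene-1,4-dioxadispiro[4.2.5.2]pentadecan-11-ol
Product: 23 (8S,9R)-8-bromo-9-hydroxy-7,7-dimethyl-11-methylidenespiro[5.5]undecan-3-one
Conditions: HCl (1 M), THF, 0 °C to rt
Reagents that add atoms: water, O
Why: Acid-catalysed hydrolysis of the dioxolane; the bromohydrin and the 1,1-disubstituted alkene tolerate dilute acid at room temperature. Ring B remains symmetric, so no stereocentre is added.

Step 15
Reactants: 23 (8S,9R)-8-bromo-9-hydroxy-7,7-dimethyl-11-methylidenespiro[5.5]undecan-3-one
Product: 24 (2S,6S,8S,9R)-8-bromo-2-chloro-9-hydroxy-7,7-dimethyl-11-methylidenespiro[5.5]undecan-3-one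
Conditions: NCS, trans-4,5-diphenylimidazolidine (20 mol %, the enantiomer that delivers 24), 2-nitrobenzoic acid (20 mol %), MeCN, −24 °C
Reagents that add atoms: N-chlorosuccinimide, O=C1CCC(=O)N1Cl
Why: Enamine-catalysed α-chlorination of a ketone with a chiral secondary amine: ring B is a chair with the C5 arm equatorial and the C1 arm axial, and the axial arm blocks the syn face of both α-carbons, so chlorine enters anti to it and ends equatorial, cis to C5. The catalyst accepts only one enantioface of an enamine, and with the face fixed by the ring this becomes a choice of the enamine toward C10 over that toward C8, which sets C6 (S) together with C10 (S). The remote ring A stereocentres only turn the minor outcome into a separable diastereomer.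

Step 16
Reactants: 24 (2S,6S,8S,9R)-8-bromo-2-chloro-9-hydroxy-7,7-dimethyl-11-methylidenespiro[5.5]undecan-3-one
Product: 25 (2S,3R,6S,8S,9R)-2-bromo-8-chloro-1,1,9-trimethyl-5-methylidenespiro[5.5]undecane-3,9-diol
Conditions: MeTi(OiPr)3 (3 equiv), THF, −20 °C to rt; aqueous work-up
Reagents that add atoms: methyltitanium triisopropoxide, C[Ti](OC(C)C)(OC(C)C)OC(C)C
Why: Addition of a methyltitanium reagent to the α-chloro ketone: in the locked chair the bulky, non-basic reagent attacks C9 along the equatorial direction, placing methyl equatorial and hydroxyl axial, cis to the equatorial chlorine at C10. This is the sense generally found for organometallic additions to 2-chlorocyclohexanones, so C9 (R) is set by C10 and C6 and the α-chloro ketone is not enolised.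

## Compound list

1 | 1,4-dioxaspiro[4.5]decane-8-carboxylic acid | OC(=O)C1CCC2(OCCO2)CC1 | starting material
2 | 1-bromo-3-methylbut-2-ene (prenyl bromide) | CC(C)=CCBr | starting material
3 | 3-methylbut-2-en-1-yl 1,4-dioxaspiro[4.5]decane-8-carboxylate | CC(C)=CCOC(=O)C1CCC2(OCCO2)CC1 | intermediate
4 | [(1,4-dioxaspiro[4.5]decan-8-ylidene)(3-methylbut-2-en-1-yloxy)methoxy]trimethylsilane (silyl ketene acetal, formed in the flask) | CC(C)=CCOC(O[Si](C)(C)C)=C1CCC2(OCCO2)CC1 | intermediate
5 | trimethylsilyl 8-(2-methylbut-3-en-2-yl)-1,4-dioxaspiro[4.5]decane-8-carboxylate (formed in the flask) | C=CC(C)(C)C1(CCC2(OCCO2)CC1)C(=O)O[Si](C)(C)C | intermediate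
6 | 8-(2-methylbut-3-en-2-yl)-1,4-dioxaspiro[4.5]decane-8-carboxylic acid | C=CC(C)(C)C1(CCC2(OCCO2)CC1)C(O)=O | intermediate
7 | organoborane from 6: O-boryl ether of the reduced acid with a terminal C-boryl group, drawn as the monomeric dihydroboryl species (formed in the flask) | BOCC1(CCC2(OCCO2)CC1)C(C)(C)CCB | intermediate
8 | 3-[8-(hydroxymethyl)-1,4-dioxaspiro[4.5]decan-8-yl]-3-methylbutan-1-ol | OCC1(CCC2(OCCO2)CC1)C(C)(C)CCO | intermediate
9 | [8-(4-{[tert-butyl(dimethyl)silyl]oxy}-2-methylbutan-2-yl)-1,4-dioxaspiro[4.5]decan-8-yl]methanol | OCC1(CCC2(OCCO2)CC1)C(C)(C)CCO[Si](C)(C)C(C)(C)C | intermediate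
10 | 8-(4-{[tert-butyl(dimethyl)silyl]oxy}-2-methylbutan-2-yl)-1,4-dioxaspiro[4.5]decane-8-carbaldehyde | O=CC1(CCC2(OCCO2)CC1)C(C)(C)CCO[Si](C)(C)C(C)(C)C | intermediate
11 | tert-butyl{[3-(8-ethynyl-1,4-dioxaspiro[4.5]decan-8-yl)-3-methylbutyl]oxy}dimethylsilane | C#CC1(CCC2(OCCO2)CC1)C(C)(C)CCO[Si](C)(C)C(C)(C)C | intermediate
12 | 3-(8-ethynyl-1,4-dioxaspiro[4.5]decan-8-yl)-3-methylbutan-1-ol | C#CC1(CCC2(OCCO2)CC1)C(C)(C)CCO | intermediate
13 | 3-(8-ethynyl-1,4-dioxaspiro[4.5]decan-8-yl)-3-methylbutanal | C#CC1(CCC2(OCCO2)CC1)C(C)(C)CC=O | intermediate
14 | tert-butyl diazoacetate | CC(C)(C)OC(=O)C=[N+]=[N-] | starting material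
15 | tert-butyl 5-(8-ethynyl-1,4-dioxaspiro[4.5]decan-8-yl)-5-methyl-3-oxohexanoate | C#CC1(CCC2(OCCO2)CC1)C(C)(C)CC(=O)CC(=O)OC(C)(C)C | intermediate
16 | tert-butyl 11-hydroxy-13,13-dimethyl-9-methylidene-1,4-dioxadispiro[4.2.5.2]pentadec-10-ene-10-carboxylate (enol form of the ring A β-keto ester) | C=C1C(C(=O)OC(C)(C)C)=C(O)CC(C)(C)C12CCC3(OCCO3)CC2 | intermediate
17 | dilithium dianion of 16, deprotonated at the enol oxygen and at C4 (formed in the flask) | [Li+].[Li+].C=C1C(=C([O-])OC(C)(C)C)C([O-])=CC(C)(C)C12CCC3(OCCO3)CC2 | intermediate
18 | tert-butyl 12-bromo-11-hydroxy-13,13-dimethyl-9-methylidene-1,4-dioxadispiro[4.2.5.2]pentadec-10-ene-10-carboxylate (racemic at C4, enol form) | C=C1C(C(=O)OC(C)(C)C)=C(O)C(Br)C(C)(C)C12CCC3(OCCO3)CC2 | intermediate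
19 | trimethylsilyl 12-bromo-13,13-dimethyl-9-methylidene-11-[(trimethylsilyl)oxy]-1,4-dioxadispiro[4.2.5.2]pentadec-10-ene-10-carboxylate (formed in the flask) | C=C1C(C(=O)O[Si](C)(C)C)=C(O[Si](C)(C)C)C(Br)C(C)(C)C12CCC3(OCCO3)CC2 | intermediate
20 | 12-bromo-11-hydroxy-13,13-dimethyl-9-methylidene-1,4-dioxadispiro[4.2.5.2]pentadec-10-ene-10-carboxylic acid (β-keto acid, enol form, formed in the flask) | C=C1C(C(O)=O)=C(O)C(Br)C(C)(C)C12CCC3(OCCO3)CC2 | intermediate
21 | 10-bromo-9,9-dimethyl-13-methylidene-1,4-dioxadispiro[4.2.5.2]pentadecan-11-one (racemic) | C=C1CC(=O)C(Br)C(C)(C)C12CCC3(OCCO3)CC2 | intermediate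
22 | (10S,11R)-10-bromo-9,9-dimethyl-13-methylidene-1,4-dioxadispiro[4.2.5.2]pentadecan-11-ol (3R,4S in the text numbering; hydroxyl cis to bromine) | C=C1C[C@@H](O)[C@@H](Br)C(C)(C)C12CCC3(OCCO3)CC2 | intermediate
23 | (8S,9R)-8-bromo-9-hydroxy-7,7-dimethyl-11-methylidenespiro[5.5]undecan-3-one | C=C1C[C@@H](O)[C@@H](Br)C(C)(C)C12CCC(=O)CC2 | intermediate
24 | (2S,6S,8S,9R)-8-bromo-2-chloro-9-hydroxy-7,7-dimethyl-11-methylidenespiro[5.5]undecan-3-one (chlorine equatorial, cis to the C5 arm across ring B) | C=C1C[C@@H](O)[C@@H](Br)C(C)(C)[C@]12CCC(=O)[C@@H](Cl)C2 | intermediate
25 | (2S,3R,6S,8S,9R)-2-bromo-8-chloro-1,1,9-trimethyl-5-methylidenespiro[5.5]undecane-3,9-diol (3R,4S,6S,9R,10S in the text numbering) | C=C1C[C@@H](O)[C@@H](Br)C(C)(C)[C@]12CC[C@@](C)(O)[C@@H](Cl)C2 | target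

Total step count: 16. Longest linear sequence: 16 steps, from 1 to 25.

## Least certain steps

Step 10 (key step). The exocyclic double bond may migrate into conjugation with the ester under the Lewis acid and traces of HNTf2. The dioxolane may be opened by the indium salt. Closure onto an alkyne flanked by two quaternary carbons may be slow enough for alkyne hydration or oligomerisation to compete. Material whose double bond has migrated is not lost, since double deprotonation in step 11 leads to the same dianion 17. Fallback: starting from 15, silylation with TBSOTf and Et3N should give the silyl enol ether tert-butyl (2Z)-3-{[tert-butyl(dimethyl)silyl]oxy}-5-(8-ethynyl-1,4-dioxaspiro[4.5]decan-8-yl)-5-methylhex-2-enoate F1. A cationic monovalent gold catalyst (Ph3PAuCl with AgSbF6, CH2Cl2–MeOH, rt) would then activate the alkyne as a π-complex for outer-sphere attack by the enol ether carbon C2. Protodeauration and loss of the silyl group to methanol return the route at 16. This replaces inner-sphere enolate carbometalation under a strong Lewis acid by π-acid catalysis on a neutral nucleophile.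

Step 11. The second deprotonation at the hindered C4 methylene may be incomplete. Bromine may be transferred to C2 or to the methylidene terminus of the delocalised first enolate. Proton exchange between the brominated monoanion and unreacted dianion may lead to double bromination. Fallback: starting from aldehyde 13, enamine-catalysed α-bromination (pyrrolidine and benzoic acid as catalysts, 4,4-dibromo-2,6-di-tert-butylcyclohexa-2,5-dienone) should give 2-bromo-3-(8-ethynyl-1,4-dioxaspiro[4.5]decan-8-yl)-3-methylbutanal F2. Roskamp homologation of F2 with 14 and SnCl2 would give tert-butyl 4-bromo-5-(8-ethynyl-1,4-dioxaspiro[4.5]decan-8-yl)-5-methyl-3-oxohexanoate F3, and In(NTf2)3 cyclisation of F3 returns the route at 18. Bromine is then introduced where only one enolisable position exists and is carried through the ring closure as a spectator.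

Step 12. Once the ester is gone the β,γ double bond may slip into conjugation with the C3 ketone through the dienol. The silyl triflate may open the dioxolane, and decarboxylation of the enolised acid may be sluggish. Running the hydrolysis in the buffer of step 13 and reducing without isolation would shorten the life of the sensitive ketone. Fallback: starting from 18, ester exchange with 2-(trimethylsilyl)ethanol in toluene at 100 °C (through the acyl ketene) should give 2-(trimethylsilyl)ethyl 12-bromo-11-hydroxy-13,13-dimethyl-9-methylidene-1,4-dioxadispiro[4.2.5.2]pentadec-10-ene-10-carboxylate F4. TBAF buffered with acetic acid (THF, rt) would fragment the ester to the carboxylate, which decarboxylates and returns the route at 21. This replaces electrophilic ester cleavage by a fluoride-triggered fragmentation near neutral pH.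

Step 13. Epimerisation at C4 may be slower than reduction, so that conversion stops at half and only a kinetic resolution results. Enolisation toward C2 may move the double bond into conjugation. The panel may hold no enzyme with the required sense for both centres. Fallback: starting from 21, reduction with L-Selectride (THF, −78 °C) should give the racemic cis bromohydrin (10S*,11R*)-10-bromo-9,9-dimethyl-13-methylidene-1,4-dioxadispiro[4.2.5.2]pentadecan-11-ol F5. Lipase-catalysed acetylation (Burkholderia cepacia lipase, vinyl acetate) is expected by the usual empirical rule to acylate the (3R) enantiomer, giving (10S,11R)-10-bromo-9,9-dimethyl-13-methylidene-1,4-dioxadispiro[4.2.5.2]pentadecan-11-yl acetate F6, which is separated from the unreacted enantiomer. Methanolysis (K2CO3, MeOH) returns the route at 22, at the cost of at most half of the material.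

Step 15. Discrimination between C8 and C10, which fixes C6, may be poor if the face bias of the ring B chair and the enantioface preference of the catalyst do not reinforce each other. Catalyst turnover may be slow on a 4,4-disubstituted cyclohexanone. A second chlorination or attack of the chlorinating agent on the methylidene may intervene. Fallback: starting from 23, deprotonation with lithium (R,R)-bis(1-phenylethyl)amide in the presence of TMSCl (THF, −78 °C) should remove one of the two diastereotopic axial α-protons and silylate the C3 hydroxyl. The product is {[(6S,8S,9R)-8-bromo-7,7-dimethyl-11-methylidenespiro[5.5]undec-2-ene-3,9-diyl]bis(oxy)}bis(trimethylsilane) F7, with the enol ether toward C10. Chlorination of F7 with NCS (THF, 0 °C), then mild acidic methanol to free the C3 hydroxyl, returns the route at 24. The choice of C10 over C8 is then made by the base alone, and the face of chlorination is left to the ring, where the equatorial chloride is also the thermodynamic one.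

## Further compounds

F1 | step 10 | tert-butyl (2Z)-3-{[tert-butyl(dimethyl)silyl]oxy}-5-(8-ethynyl-1,4-dioxaspiro[4.5]decan-8-yl)-5-methylhex-2-enoate | C#CC1(CCC2(OCCO2)CC1)C(C)(C)C/C(O[Si](C)(C)C(C)(C)C)=C/C(=O)OC(C)(C)C
F2 | step 11 | 2-bromo-3-(8-ethynyl-1,4-dioxaspiro[4.5]decan-8-yl)-3-methylbutanal (racemic) | C#CC1(CCC2(OCCO2)CC1)C(C)(C)C(Br)C=O
F3 | step 11 | tert-butyl 4-bromo-5-(8-ethynyl-1,4-dioxaspiro[4.5]decan-8-yl)-5-methyl-3-oxohexanoate (racemic) | C#CC1(CCC2(OCCO2)CC1)C(C)(C)C(Br)C(=O)CC(=O)OC(C)(C)C
F4 | step 12 | 2-(trimethylsilyl)ethyl 12-bromo-11-hydroxy-13,13-dimethyl-9-methylidene-1,4-dioxadispiro[4.2.5.2]pentadec-10-ene-10-carboxylate (racemic, enol form) | C=C1C(C(=O)OCC[Si](C)(C)C)=C(O)C(Br)C(C)(C)C12CCC3(OCCO3)CC2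
F5 | step 13 | (10S*,11R*)-10-bromo-9,9-dimethyl-13-methylidene-1,4-dioxadispiro[4.2.5.2]pentadecan-11-ol (racemic cis bromohydrin, both enantiomers drawn) | C=C1C[C@@H](O)[C@@H](Br)C(C)(C)C12CCC3(OCCO3)CC2.C=C1C[C@H](O)[C@H](Br)C(C)(C)C12CCC3(OCCO3)CC2
F6 | step 13 | (10S,11R)-10-bromo-9,9-dimethyl-13-methylidene-1,4-dioxadispiro[4.2.5.2]pentadecan-11-yl acetate | C=C1C[C@@H](OC(C)=O)[C@@H](Br)C(C)(C)C12CCC3(OCCO3)CC2
F7 | step 15 | {[(6S,8S,9R)-8-bromo-7,7-dimethyl-11-methylidenespiro[5.5]undec-2-ene-3,9-diyl]bis(oxy)}bis(trimethylsilane) | C=C1C[C@@H](O[Si](C)(C)C)[C@@H](Br)C(C)(C)[C@]12CCC(O[Si](C)(C)C)=CC2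
A1 | alternative 1 | spiro 2-chlorocyclohexa-2,5-dienone carrying ring A of 25 as its C3 tert-butyldimethylsilyl ether | C=C1C[C@@H](O[Si](C)(C)C(C)(C)C)[C@@H](Br)C(C)(C)[C@]12C=CC(=O)C(Cl)=C2
A2 | alternative 1 | spiro trimethylsilyloxycyclopentadiene carrying ring A of 25 as its C3 tert-butyldimethylsilyl ether | C=C1C[C@@H](O[Si](C)(C)C(C)(C)C)[C@@H](Br)C(C)(C)[C@]12C=CC(O[Si](C)(C)C)=C2
A3 | alternative 2 | spiro 3-methoxy-5-methylcyclohexa-2,5-dienone with ring B as its C9 ethylene ketal | O=C1C=C(OC)C2(CCC3(OCCO3)CC2)C(C)=C1
A4 | alternative 2 | 4-{2-[2-(2-iodoethyl)-1,3-dioxolan-2-yl]ethyl}-3-methoxy-5-methylphenol | Oc1cc(OC)c(CCC2(CCI)OCCO2)c(C)c1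
A5 | alternative 3 | (10S,11R)-10-bromo-9,9-dimethyl-13-methylidene-1,4-dioxadispiro[4.2.5.2]pentadecan-11-ol (identical with 22) | C=C1C[C@@H](O)[C@@H](Br)C(C)(C)C12CCC3(OCCO3)CC2
A6 | alternative 3 | (2S)-2-bromo-3-methyl-3-[8-(prop-1-en-2-yl)-1,4-dioxaspiro[4.5]decan-8-yl]butanal | CC(=C)C1(CCC2(OCCO2)CC1)C(C)(C)[C@H](Br)C=O
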